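## Analysis of the target

The target is (2E)-5-[(2S,3S)-3-[(3E,7E)-10-(furan-3-yl)-3,7-dimethyldeca-3,7-dien-1-yl]-2-methyloxiran-2-yl]-2-methylpent-2-enoic acid, C25H36O4, a linear furanosesterterpenoid. The chain is numbered C1 (carboxyl carbon) to C17, with methyl groups on C2, C6, C10 and C14 and the furan-3-yl ring on C17; these locants are used for every intermediate. There is no carbocycle: the only rings are the furan and the oxirane C6–O–C7. The two stereocentres are the quaternary C6 (CH3, C5, O) and the tertiary C7 (H, C8, O). Both are S and trans-related (C5 and C8 on opposite faces), so the oxirane is the oxide of an E-C6=C7 alkene taken from its Si,Si face. No other stereocentre exists that could relay chirality. The three alkenes C2=C3 (conjugated with the acid), C10=C11 and C14=C15 are all trisubstituted and E. Sensitive groups are the furan (acid, electrophilic halogen, peracids, dioxiranes), the trisubstituted oxirane (Brønsted and Lewis acids) and the skipped polyene, which cyclises once a cation is formed on it. The difficulty is that the oxirane sits on one of three chemically equivalent trisubstituted alkene positions (C6=C7, C10=C11, C14=C15) in an unfunctionalised chain and must be placed there site- and enantioselectively. The feature the route uses is the 1,4-relation between the oxirane oxygen on C6 and C3 (O–C6–C5–C4–C3). While C3 is still a carboxyl carbon, its oxygen reaches C6 through a five-membered ring, the γ-lactone O–C3(=O)–C4–C5–C6, whereas C10=C11 and C14=C15 would need 9- and 13-membered rings.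

## Retrosynthetic reasoning

C2=C3 and the ester. Acid 15 is traced to its ethyl ester 14, and 14 is cut at C2=C3 into aldehyde 13 and a stabilised α-methyl phosphorane that brings C1, C2 and the 2-methyl group (the reagent of step 9). This alkene is cut because its E geometry is the thermodynamic one and an olefination delivers it without help. The conjugated acid then appears only at the end, so no earlier step has to tolerate it. The forward steps must give the E-enoate and then saponify without touching the oxirane.

Oxidation state of C3. Aldehyde 13 comes from methyl ester 12 by partial reduction. C3 must be a carboxyl carbon once, for the key step, and an aldehyde once, for the olefination.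

Oxirane C7–O bond and the temporary lactone. In 12 the C7–O bond is cut and the oxygen on C6 is reassigned to a lactone, which leads to iodolactone 10. In the forward direction methoxide opens the lactone to the iodohydrin ester 11, and its C6 alkoxide displaces iodide at C7 with inversion. The oxirane, the most fragile group, is thus made only after all carbanion chemistry in the C3–C5 region, and the ring that is not in the target is destroyed in the same operation.

Key disconnection, C6–O and C7–I. Cutting both bonds of 10 removes both stereocentres and leaves the achiral, all-E trienoic acid 9. The forward reaction is an enantioselective iodolactonisation. It has to choose C6=C7 among three like alkenes, which the ring size does for it, add O and I anti across the E alkene, which fixes the relative configuration, and choose one alkene face, which is the task of the catalyst.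

C4–C5. Acid 9 is cut between the allylic carbon C5 and C4 into allylic bromide 8 and a two-carbon carboxylic acid dianion (the reagent of step 5). The cut is made here because C5 is the E-methyl carbon of a farnesyl terminus, so C5 to C16 with three methyl groups and two E alkenes can be bought in one piece. Bromide 8 comes from allylic alcohol 7.

C16–C17. Alcohol 7 is cut between the furylmethyl carbon C17 and the allylic carbon C16 into Grignard reagent 6 and the allylic acetate 2, whose acetate serves directly as the leaving group. Reagent 6 comes from chloride 5, and 5 from alcohol 3 by way of mesylate 4. The forward coupling must be α-selective and keep the C14=C15 geometry.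

C5–O. Hydroxy acetate 2 comes from farnesyl acetate 1 by allylic oxidation of the terminal E-methyl group, which installs the only handle needed for the C4–C5 bond.

## Alternatives that were turned down

Alternative 1: This is the textbook route, a hydroxyl-directed epoxidation followed by C4–C5 bond formation next to the oxirane. Sharpless asymmetric epoxidation of allylic alcohol 7 with L-(+)-diethyl tartrate would give the epoxy alcohol A1; its triflate A2 would be displaced at C5 by an acetate enolate to reach 12. On paper it is two steps shorter than the chosen sequence from 7 to 12. It was not made the main line for three reasons. The stereodefining reagent needs a hydroxyl group on C5, where the target has a plain methylene, so the C5–O bond must be exchanged for C5–C4 after the oxirane exists. That exchange is an SN2 reaction of a basic carbon nucleophile at a primary carbon flanked by the fully substituted oxirane carbon C6. A1 is a 2,3-epoxy alcohol open to Payne rearrangement under base, and A2 is a highly reactive sulfonate next to an oxirane. The least secure C–C bond formation would therefore fall after the stereocentres, on the most fragile intermediate. It is kept as the fallback of step 6.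

Alternative 2: Here only the two C–O bonds of the oxirane are cut, on the complete carbon skeleton. The tetraenoate A3, reachable from bromide 8 by one γ-selective alkylation of a tiglate dienolate, would be epoxidised late with a chiral dioxirane (Shi epoxidation). This is the shortest route on paper. It was turned down because C6=C7, C10=C11 and C14=C15 carry the same substitution and nearly the same electron density, so a reagent with no handle on the substrate cannot tell them apart; only C2=C3 is set apart, by conjugation. Epoxidation would be spread over three sites and over multiple additions, and the electron-rich furan would be oxidised by the dioxirane as well. The step count gained would be lost in a separation that has no structural basis for success.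

Alternative 3: This is a convergent cut at C8–C9. The C1–C8 epoxy triflate A4 (from geranyl acetate by allylic oxidation, adjustment to the enoate, Sharpless epoxidation and triflation) would alkylate the carbanion of the C9–C17 allylic sulfone A5 to give the sulfone A6, and reductive desulfonylation would finish the chain. It was turned down for three reasons. Two separate allylic oxidations and two fragment syntheses make it several steps longer. The sulfonyl carbanion is a Michael donor towards the enoate of A4. The reductive removal of an allylic sulfone from A6 (dissolving metal or palladium with hydride) would have to spare an oxirane and an enoate, and tends to move or scramble the adjacent C10=C11 alkene.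

Key step: step 6

## Route

Step 1
Reactants: 1 (2E,6E)-3,7,11-trimethyldodeca-2,6,10-trien-1-yl acetate (trans,trans-farnesyl acetate)
Product: 2 (2E,6E,10E)-12-hydroxy-3,7,11-trimethyldodeca-2,6,10-trien-1-yl acetate
Conditions: SeO2 (cat.), salicylic acid (cat.), t-BuOOH (70% aq.), CH2Cl2, 0 °C to rt, stopped before full conversion
Reagents that add atoms: selenium dioxide, O=[Se]=O (catalytic oxygen carrier); tert-butyl hydroperoxide, CC(C)(C)OO (terminal oxidant that supplies the oxygen atom)
Why: Catalytic SeO2 allylic oxidation (ene reaction, then [2,3]-sigmatropic shift) should attack the most electron-rich and least hindered terminal alkene at the methyl group trans to the chain, giving the E-allylic alcohol; the alkene next to the acetate is deactivated.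

Step 2
Reactants: 3 furan-3-ylmethanol
Product: 5 3-(chloromethyl)furan, via furan-3-ylmethyl methanesulfonate 4 (not isolated)
Conditions: MsCl, 2,4,6-collidine, LiCl, DMF, 0 °C; used at once as a cold ethereal solution
Reagents that add atoms: lithium chloride, [Li+].[Cl-]
Why: Mesylation followed by SN2 exchange with chloride in a buffered, acid-free medium should give the labile furylmethyl chloride without ring alkylation or polymerisation.

Step 3
Reactants: 5 3-(chloromethyl)furan; 2 (2E,6E,10E)-12-hydroxy-3,7,11-trimethyldodeca-2,6,10-trien-1-yl acetate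
Product: 7 (2E,6E,10E)-13-(furan-3-yl)-2,6,10-trimethyltrideca-2,6,10-trien-1-ol, via (furan-3-ylmethyl)magnesium chloride 6 (not isolated)
Conditions: Mg, THF, 0 °C to rt; then 2 (0.4 equiv relative to 6), Li2CuCl4 (5 mol%), THF, −30 to 0 °C, Grignard added fast; aq. NH4Cl
Reagents that add atoms: none
Why: Copper-catalysed allylic substitution of a primary allylic acetate by a Grignard reagent; fast addition at low temperature favours the diorganocuprate path and α-attack with retention of the E alkene, the γ-carbon being fully substituted, and the first equivalent of 6 only deprotonates the hydroxyl group.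

Step 4
Reactants: 7 (2E,6E,10E)-13-(furan-3-yl)-2,6,10-trimethyltrideca-2,6,10-trien-1-ol
Product: 8 3-[(3E,7E,11E)-13-bromo-4,8,12-trimethyltrideca-3,7,11-trien-1-yl]furan
Conditions: CBr4, PPh3, CH2Cl2, −20 to 0 °C; used crude after filtration
Reagents that add atoms: carbon tetrabromide, BrC(Br)(Br)Br
Why: Appel reaction; SN2 displacement on the alkoxyphosphonium ion under neutral conditions should spare the furan and the polyene and give the primary allylic bromide without allylic shift.

Step 5
Reactants: 8 3-[(3E,7E,11E)-13-bromo-4,8,12-trimethyltrideca-3,7,11-trien-1-yl]furan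
Product: 9 (4E,8E,12E)-15-(furan-3-yl)-4,8,12-trimethylpentadeca-4,8,12-trienoic acid
Conditions: AcOH, LDA (2 equiv per AcOH), THF/DMPU, 0 to 40 °C; then 8, 0 °C to rt; aq. KHSO4
Reagents that add atoms: acetic acid, CC(=O)O (as its dilithium dianion)
Why: Alkylation of a carboxylic acid dianion by a reactive primary allylic bromide should form C4–C5 by direct SN2 (the γ-carbon is trisubstituted) and give the γ,δ-unsaturated acid in one operation, with no ester to cleave.

Step 6
Reactants: 9 (4E,8E,12E)-15-(furan-3-yl)-4,8,12-trimethylpentadeca-4,8,12-trienoic acid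
Product: 10 (5S)-5-[(1R,4E,8E)-11-(furan-3-yl)-1-iodo-4,8-dimethylundeca-4,8-dien-1-yl]-5-methyloxolan-2-one
Conditions: NIS, chiral BINOL-derived bifunctional amidine catalyst (10 mol%; the enantiomer that directs iodine to the Re face of C7), toluene/CH2Cl2, −50 °C, dark
Reagents that add atoms: N-iodosuccinimide, O=C1CCC(=O)N1I
Why: Proposed new method: catalyst-controlled enantioselective 5-exo iodolactonisation of a purely aliphatic (E)-trisubstituted γ,δ-unsaturated acid that also carries two further trisubstituted alkenes and a furan; the closest known reaction type is the catalytic asymmetric iodolactonisation of 4- and 5-substituted alkenoic acids with NIS under chiral bifunctional Brønsted base/hydrogen-bond-donor catalysis. The amidine should bind the carboxylic acid of 9 as an ion pair while the acidic site of the catalyst activates NIS, so that I+ is passed on inside the chiral pocket to the alkene next to the bound carboxylate. The carboxylate oxygen then opens the iodiranium ion at the tertiary carbon C6, anti to iodine; the γ-lactone ring O–C3–C4–C5–C6 closes in the 5-exo mode with Markovnikov orientation, since the 6-endo alternative would need attack at the secondary C7. Site selectivity needs no reagent control: iodiranium formation is reversible and only C6=C7 has the nucleophile within reach of a five-membered ring, whereas C10=C11 and C14=C15 would need 9- and 13-membered rings. C6 (S) is set by the catalyst, which has to deliver iodine to the Re face of C7 (C6 > C8 > H) and oxygen to the Si face of C6 (C7 > C5 > CH3); C7 (R) follows from the anti addition to the E alkene, so the two centres are set as a pair. The catalyst therefore has to supply facial selectivity only; low temperature, an apolar solvent and the absence of free acid or Lewis acid should keep furan iodination, cation–olefin cyclisation and the uncatalysed background reaction slow.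

Step 7
Reactants: 10 (5S)-5-[(1R,4E,8E)-11-(furan-3-yl)-1-iodo-4,8-dimethylundeca-4,8-dien-1-yl]-5-methyloxolan-2-one
Product: 12 methyl 3-[(2S,3S)-3-[(3E,7E)-10-(furan-3-yl)-3,7-dimethyldeca-3,7-dien-1-yl]-2-methyloxiran-2-yl]propanoate, via ring-opened iodohydrin methyl ester 11 (not isolated)
Conditions: K2CO3, MeOH, 0 °C to rt
Reagents that add atoms: methanol, CO
Why: Methoxide opens the γ-lactone and the released tertiary C6 alkoxide displaces iodide at C7 in an intramolecular SN2 (Williamson-type oxirane closure) with inversion, so 7R becomes 7S while C6 is untouched; the irreversible closure pulls the lactone/ester equilibrium to 12.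

Step 8
Reactants: 12 methyl 3-[(2S,3S)-3-[(3E,7E)-10-(furan-3-yl)-3,7-dimethyldeca-3,7-dien-1-yl]-2-methyloxiran-2-yl]propanoate
Product: 13 3-[(2S,3S)-3-[(3E,7E)-10-(furan-3-yl)-3,7-dimethyldeca-3,7-dien-1-yl]-2-methyloxiran-2-yl]propanal
Conditions: DIBAL-H (1.05 equiv), CH2Cl2, −78 °C; MeOH, then aq. Rochelle salt
Reagents that add atoms: none
Why: Partial reduction of a methyl ester by DIBAL-H stops at the tetrahedral aluminium hemiacetal at −78 °C; oxirane, furan and alkenes should be inert at this temperature.

Step 9
Reactants: 13 3-[(2S,3S)-3-[(3E,7E)-10-(furan-3-yl)-3,7-dimethyldeca-3,7-dien-1-yl]-2-methyloxiran-2-yl]propanal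
Product: 14 ethyl (2E)-5-[(2S,3S)-3-[(3E,7E)-10-(furan-3-yl)-3,7-dimethyldeca-3,7-dien-1-yl]-2-methyloxiran-2-yl]-2-methylpent-2-enoate
Conditions: Ph3P=C(Me)CO2Et, CH2Cl2, rt
Reagents that add atoms: ethyl 2-(triphenyl-λ5-phosphanylidene)propanoate, CCOC(=O)C(C)=P(c1ccccc1)(c1ccccc1)c1ccccc1
Why: Wittig olefination with an α-branched stabilised ylide is under thermodynamic control in the oxaphosphetane and should give the E-trisubstituted enoate (C1 trans to C4) under neutral conditions that do not touch the oxirane.

Step 10
Reactants: 14 ethyl (2E)-5-[(2S,3S)-3-[(3E,7E)-10-(furan-3-yl)-3,7-dimethyldeca-3,7-dien-1-yl]-2-methyloxiran-2-yl]-2-methylpent-2-enoate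
Product: 15 (2E)-5-[(2S,3S)-3-[(3E,7E)-10-(furan-3-yl)-3,7-dimethyldeca-3,7-dien-1-yl]-2-methyloxiran-2-yl]-2-methylpent-2-enoic acid
Conditions: LiOH·H2O, THF/MeOH/H2O, rt; aq. KHSO4 to pH 4–5 at 0 °C
Reagents that add atoms: lithium hydroxide, [Li+].[OH-]
Why: Saponification by acyl–oxygen cleavage; a trisubstituted oxirane is inert to hydroxide at room temperature, the carboxylate cannot reach it across the E alkene, and the mild cold acidification protects oxirane and furan.

## Compound list

1 | (2E,6E)-3,7,11-trimethyldodeca-2,6,10-trien-1-yl acetate | CC(=O)OC/C=C(\C)CC/C=C(\C)CCC=C(C)C | starting material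
2 | (2E,6E,10E)-12-hydroxy-3,7,11-trimethyldodeca-2,6,10-trien-1-yl acetate | CC(=O)OC/C=C(\C)CC/C=C(\C)CC/C=C(\C)CO | intermediate
3 | furan-3-ylmethanol | OCc1ccoc1 | starting material
4 | furan-3-ylmethyl methanesulfonate | CS(=O)(=O)OCc1ccoc1 | intermediate
5 | 3-(chloromethyl)furan | ClCc1ccoc1 | intermediate
6 | (furan-3-ylmethyl)magnesium chloride | Cl[Mg]Cc1ccoc1 | intermediate
7 | (2E,6E,10E)-13-(furan-3-yl)-2,6,10-trimethyltrideca-2,6,10-trien-1-ol | C/C(=C\CCc1ccoc1)CC/C=C(\C)CC/C=C(\C)CO | intermediate
8 | 3-[(3E,7E,11E)-13-bromo-4,8,12-trimethyltrideca-3,7,11-trien-1-yl]furan | C/C(=C\CCc1ccoc1)CC/C=C(\C)CC/C=C(\C)CBr | intermediate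
9 | (4E,8E,12E)-15-(furan-3-yl)-4,8,12-trimethylpentadeca-4,8,12-trienoic acid | C/C(=C\CCc1ccoc1)CC/C=C(\C)CC/C=C(\C)CCC(=O)O | intermediate
10 | (5S)-5-[(1R,4E,8E)-11-(furan-3-yl)-1-iodo-4,8-dimethylundeca-4,8-dien-1-yl]-5-methyloxolan-2-one | C/C(=C\CCc1ccoc1)CC/C=C(\C)CC[C@@H](I)[C@]1(C)CCC(=O)O1 | intermediate
11 | methyl (4S,5R,8E,12E)-15-(furan-3-yl)-4-hydroxy-5-iodo-4,8,12-trimethylpentadeca-8,12-dienoate (formed as its potassium alkoxide) | C/C(=C\CCc1ccoc1)CC/C=C(\C)CC[C@@H](I)[C@@](C)(O)CCC(=O)OC | intermediate
12 | methyl 3-[(2S,3S)-3-[(3E,7E)-10-(furan-3-yl)-3,7-dimethyldeca-3,7-dien-1-yl]-2-methyloxiran-2-yl]propanoate | C/C(=C\CCc1ccoc1)CC/C=C(\C)CC[C@@H]1O[C@@]1(C)CCC(=O)OC | intermediate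
13 | 3-[(2S,3S)-3-[(3E,7E)-10-(furan-3-yl)-3,7-dimethyldeca-3,7-dien-1-yl]-2-methyloxiran-2-yl]propanal | C/C(=C\CCc1ccoc1)CC/C=C(\C)CC[C@@H]1O[C@@]1(C)CCC=O | intermediate
14 | ethyl (2E)-5-[(2S,3S)-3-[(3E,7E)-10-(furan-3-yl)-3,7-dimethyldeca-3,7-dien-1-yl]-2-methyloxiran-2-yl]-2-methylpent-2-enoate | C/C(=C\CCc1ccoc1)CC/C=C(\C)CC[C@@H]1O[C@@]1(C)CC/C=C(\C)C(=O)OCC | intermediate
15 | (2E)-5-[(2S,3S)-3-[(3E,7E)-10-(furan-3-yl)-3,7-dimethyldeca-3,7-dien-1-yl]-2-methyloxiran-2-yl]-2-methylpent-2-enoic acid | C/C(=C\CCc1ccoc1)CC/C=C(\C)CC[C@@H]1O[C@@]1(C)CC/C=C(\C)C(=O)O | target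

## Step count and least certain steps

Total step count: 10. Longest linear sequence: 9 steps (steps 1 and 3 to 10, from 1); step 2 is the side branch.

Step 6 (key step, proposed new method). The most likely failure is poor facial selectivity: the alkene bears only alkyl groups and gives the catalyst no aryl or polar contact beyond the bound carboxylate. A competing uncatalysed iodolactonisation would lower the enantiomeric purity further, and slow electrophilic iodination of the furan is a secondary risk. The fallback uses known chemistry, sets out from 7 and returns at 12. Sharpless asymmetric epoxidation of 7 (Ti(OiPr)4, L-(+)-diethyl tartrate, t-BuOOH, 4 Å sieves, CH2Cl2, −20 °C) should deliver oxygen to the Si face of C7 under control of the allylic hydroxyl group and give [(2S,3S)-3-[(3E,7E)-10-(furan-3-yl)-3,7-dimethyldeca-3,7-dien-1-yl]-2-methyloxiran-2-yl]methanol F1. Triflation (Tf2O, 2,6-lutidine, CH2Cl2, −78 °C) gives [(2S,3S)-3-[(3E,7E)-10-(furan-3-yl)-3,7-dimethyldeca-3,7-dien-1-yl]-2-methyloxiran-2-yl]methyl trifluoromethanesulfonate F2. F2 is treated without isolation with the lithium enolate of methyl acetate (LDA, THF, −78 °C); SN2 at C5 forms the C4–C5 bond and gives 12.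

Step 3. The Grignard reagent may add to the acetate carbonyl instead of entering the copper cycle, and attack at the γ-carbon or loss of the C14=C15 geometry through a π-allyl copper species is possible; the free hydroxyl group also consumes reagent. The fallback sets out from 6 and returns at 7. Reagent 6 is coupled under the same copper catalysis with commercial (2E,6E)-farnesyl chloride (ClC/C=C(\C)CC/C=C(\C)CCC=C(C)C), an allylic chloride without carbonyl or hydroxyl group, to give 3-[(3E,7E)-4,8,12-trimethyltrideca-3,7,11-trien-1-yl]furan F3. Allylic oxidation of F3 with catalytic SeO2 and t-BuOOH at the terminal E-methyl group then gives 7.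

Step 5. The dianion of acetic acid is poorly soluble and strongly aggregated, so the alkylation may stall while the allylic bromide decomposes or is consumed by elimination. The fallback sets out from 8 and returns at 9. Alkylation of sodium dimethyl malonate (NaH, THF, 0 °C to rt) with 8 gives dimethyl 2-[(2E,6E,10E)-13-(furan-3-yl)-2,6,10-trimethyltrideca-2,6,10-trien-1-yl]propanedioate F4. Saponification (KOH, aq. MeOH) gives 2-[(2E,6E,10E)-13-(furan-3-yl)-2,6,10-trimethyltrideca-2,6,10-trien-1-yl]propanedioic acid F5, and decarboxylation in pyridine at 100 °C gives 9.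

Step 8. Over-reduction to the primary alcohol is the main risk, because the acyclic aluminium hemiacetal can collapse before the quench; opening of the oxirane by the Lewis acidic hydride is a lesser one. The fallback sets out from 10 and returns at 13, with the reduction moved to the lactone stage, where the cyclic hemiacetal is stable. DIBAL-H (1.1 equiv, CH2Cl2, −78 °C) reduces 10 to (5S)-5-[(1R,4E,8E)-11-(furan-3-yl)-1-iodo-4,8-dimethylundeca-4,8-dien-1-yl]-5-methyloxolan-2-ol F6. Brief treatment of F6 with K2CO3 in MeOH at 0 °C opens the lactol; the freed C6 alkoxide closes the oxirane with inversion at C7 and releases aldehyde 13.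

## Further compounds

F1 | step 6 | [(2S,3S)-3-[(3E,7E)-10-(furan-3-yl)-3,7-dimethyldeca-3,7-dien-1-yl]-2-methyloxiran-2-yl]methanol | C/C(=C\CCc1ccoc1)CC/C=C(\C)CC[C@@H]1O[C@@]1(C)CO
F2 | step 6 | [(2S,3S)-3-[(3E,7E)-10-(furan-3-yl)-3,7-dimethyldeca-3,7-dien-1-yl]-2-methyloxiran-2-yl]methyl trifluoromethanesulfonate | C/C(=C\CCc1ccoc1)CC/C=C(\C)CC[C@@H]1O[C@@]1(C)COS(=O)(=O)C(F)(F)F
F3 | step 3 | 3-[(3E,7E)-4,8,12-trimethyltrideca-3,7,11-trien-1-yl]furan | C/C(=C\CCc1ccoc1)CC/C=C(\C)CCC=C(C)C
F4 | step 5 | dimethyl 2-[(2E,6E,10E)-13-(furan-3-yl)-2,6,10-trimethyltrideca-2,6,10-trien-1-yl]propanedioate | C/C(=C\CCc1ccoc1)CC/C=C(\C)CC/C=C(\C)CC(C(=O)OC)C(=O)OC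
F5 | step 5 | 2-[(2E,6E,10E)-13-(furan-3-yl)-2,6,10-trimethyltrideca-2,6,10-trien-1-yl]propanedioic acid | C/C(=C\CCc1ccoc1)CC/C=C(\C)CC/C=C(\C)CC(C(=O)O)C(=O)O
F6 | step 8 | (5S)-5-[(1R,4E,8E)-11-(furan-3-yl)-1-iodo-4,8-dimethylundeca-4,8-dien-1-yl]-5-methyloxolan-2-ol | C/C(=C\CCc1ccoc1)CC/C=C(\C)CC[C@@H](I)[C@]1(C)CCC(O)O1
A1 | alternative 1 | [(2S,3S)-3-[(3E,7E)-10-(furan-3-yl)-3,7-dimethyldeca-3,7-dien-1-yl]-2-methyloxiran-2-yl]methanol | C/C(=C\CCc1ccoc1)CC/C=C(\C)CC[C@@H]1O[C@@]1(C)CO
A2 | alternative 1 | [(2S,3S)-3-[(3E,7E)-10-(furan-3-yl)-3,7-dimethyldeca-3,7-dien-1-yl]-2-methyloxiran-2-yl]methyl trifluoromethanesulfonate | C/C(=C\CCc1ccoc1)CC/C=C(\C)CC[C@@H]1O[C@@]1(C)COS(=O)(=O)C(F)(F)F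
A3 | alternative 2 | ethyl (2E,6E,10E,14E)-17-(furan-3-yl)-2,6,10,14-tetramethylheptadeca-2,6,10,14-tetraenoate | C/C(=C\CCc1ccoc1)CC/C=C(\C)CC/C=C(\C)CC/C=C(\C)C(=O)OCC
A4 | alternative 3 | ethyl (2E)-2-methyl-5-[(2S,3S)-2-methyl-3-{[(trifluoromethanesulfonyl)oxy]methyl}oxiran-2-yl]pent-2-enoate | FC(F)(F)S(=O)(=O)OC[C@@H]1O[C@@]1(C)CC/C=C(\C)C(=O)OCC
A5 | alternative 3 | 3-[(3E,7E)-9-(benzenesulfonyl)-4,8-dimethylnona-3,7-dien-1-yl]furan | C/C(=C\CCc1ccoc1)CC/C=C(\C)CS(=O)(=O)c1ccccc1
A6 | alternative 3 | ethyl (2E)-5-[(2S,3S)-3-[(3E,7E)-2-(benzenesulfonyl)-10-(furan-3-yl)-3,7-dimethyldeca-3,7-dien-1-yl]-2-methyloxiran-2-yl]-2-methylpent-2-enoate (both configurations at the sulfonyl carbon) | C/C(=C\CCc1ccoc1)CC/C=C(\C)C(C[C@@H]1O[C@@]1(C)CC/C=C(\C)C(=O)OCC)S(=O)(=O)c1ccccc1
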